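**Plan**
- Retrosynthesis: the C4 methylene of the upper isoflavan is taken back to a ketone, then C2–C3 and O1–C8a are cut together to give a 2-fluorodeoxybenzoin and formaldehyde. Next the C3–ring B bond is cut (methyl ketone + aryl bromide), then the bond between C4 of the lower isoflavan and ring B (chroman-4-yl cation + 2-bromo-5-methoxyphenol), and last the C3–ring F bond of the lower isoflavanone.
- Forward: ring F is joined to a preformed chromanone (rings D, E). Ring B is attached at lower C4 by Friedel–Crafts alkylation, and its bromine then carries in ring A as an acetophenone. Ring C is closed last by splicing formaldehyde between C3 and C8a.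
- Enabling feature: the upper C4 carbonyl both acidifies the C3 methylene (α to C4=O, benzylic to ring B) and activates the ortho C8a–F bond of ring A for SNAr.
- Stereochemistry: both C3 centres come from Noyori–Ikariya transfer hydrogenation with dynamic kinetic resolution of labile isoflavanones, giving (3R,4R)-cis carbinols. Lower C4 is set by attack of the arene on the cation anti to the C3 aryl group (trans). The upper C4 oxygen is removed at the end.
- All phenols travel as benzyl ethers and are released in the final hydrogenolysis.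

Key step: step 10

Remark: the half whose pyran ring is closed in the key step is called the upper unit (rings A, B, C), the 4-aryl half the lower unit (rings D, E, F), with chroman numbering in each; the sense of the transfer hydrogenation is assigned by analogy with chroman-4-one, where the (R,R)-catalyst gives the (R)-carbinol.

**Step 1**
Reactants: 1 2,6-dimethoxyphenol; 2 benzyl bromide
Product: 3 2-(benzyloxy)-1,3-dimethoxybenzene
Conditions: BnBr, K2CO3, DMF, 60 °C
Reagents that add atoms: benzyl bromide 2, BrCc1ccccc1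
Why: Williamson etherification of the acidic phenol should proceed cleanly, and benzyl is chosen so that every phenol protection falls in the final hydrogenolysis.

**Step 2**
Reactants: 3 2-(benzyloxy)-1,3-dimethoxybenzene; 4 N-bromosuccinimide
Product: 5 3-(benzyloxy)-1-bromo-2,4-dimethoxybenzene
Conditions: NBS (1.0 equiv), MeCN, 0 °C → rt
Reagents that add atoms: N-bromosuccinimide 4, O=C1CCC(=O)N1Br
Why: electrophilic aromatic bromination of a 1,2,3-trialkoxybenzene should go ortho to one methoxy and para to the other, because the central alkoxy group is twisted out of conjugation and does not direct to its own para position.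

**Step 3**
Reactants: 6 7-hydroxychroman-4-one; 2 benzyl bromide
Product: 7 7-(benzyloxy)chroman-4-one
Conditions: BnBr, K2CO3, acetone, reflux
Reagents that add atoms: benzyl bromide 2, BrCc1ccccc1
Why: Williamson etherification of the phenol, which is para to the carbonyl and therefore acidic, should be straightforward.

**Step 4**
Reactants: 7 7-(benzyloxy)chroman-4-one; 5 3-(benzyloxy)-1-bromo-2,4-dimethoxybenzene
Product: 8 rac-7-(benzyloxy)-3-[3-(benzyloxy)-2,4-dimethoxyphenyl]chroman-4-one
Conditions: Pd2(dba)3 (2 mol%), XPhos (5 mol%), NaOtBu, toluene, 80 °C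
Reagents that add atoms: none
Why: palladium-catalysed ketone α-arylation (oxidative addition of zerovalent palladium into C–Br, enolate transfer, C–C reductive elimination) is a known entry to isoflavanones from chroman-4-ones, and C3 is formed racemic and deliberately left labile.

**Step 5**
Reactants: 8 rac-7-(benzyloxy)-3-[3-(benzyloxy)-2,4-dimethoxyphenyl]chroman-4-one
Product: 9 (3R,4R)-7-(benzyloxy)-3-[3-(benzyloxy)-2,4-dimethoxyphenyl]chroman-4-ol (3,4-cis)
Conditions: RuCl[(R,R)-TsDPEN](p-cymene) (2 mol%), HCO2H/Et3N (5:2), EtOAc, 40 °C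
Reagents that add atoms: none
Why: Noyori–Ikariya asymmetric transfer hydrogenation with dynamic kinetic resolution should give one cis carbinol, because C3 epimerises through the enol under the amine while the (R,R)-catalyst reduces only the (3R)-ketone to the (4R)-alcohol.

**Step 6**
Reactants: 9 (3R,4R)-7-(benzyloxy)-3-[3-(benzyloxy)-2,4-dimethoxyphenyl]chroman-4-ol; 10 2-bromo-5-methoxyphenol
Product: 12 2-bromo-4-{(3R,4S)-7-(benzyloxy)-3-[3-(benzyloxy)-2,4-dimethoxyphenyl]chroman-4-yl}-5-methoxyphenol (3,4-trans), via lower-unit C4 benzylic cation 11 (not isolated)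
Conditions: 10 (3 equiv), Bi(OTf)3 (5 mol%), 4 Å MS, CH2Cl2, −20 → 0 °C
Reagents that add atoms: none
Why: Friedel–Crafts alkylation should work because the C4 cation is stabilised by the para 7-benzyloxy group and O1, the phenol can react only at the carbon para to OH and ortho to OMe (the other activated site carries bromine), and attack anti to the C3 aryl group sets (4S) trans to the retained (3R) centre.

**Step 7**
Reactants: 12 2-bromo-4-{(3R,4S)-7-(benzyloxy)-3-[3-(benzyloxy)-2,4-dimethoxyphenyl]chroman-4-yl}-5-methoxyphenol; 2 benzyl bromide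
Product: 13 (3R,4S)-7-(benzyloxy)-4-[4-(benzyloxy)-5-bromo-2-methoxyphenyl]-3-[3-(benzyloxy)-2,4-dimethoxyphenyl]chromane
Conditions: BnBr, K2CO3, DMF, 40 °C
Reagents that add atoms: benzyl bromide 2, BrCc1ccccc1
Why: Williamson etherification should cap the only free phenol without touching the non-acidic stereocentres.

**Step 8**
Reactants: 14 1-(2-fluoro-4-hydroxyphenyl)ethan-1-one; 2 benzyl bromide
Product: 15 1-[4-(benzyloxy)-2-fluorophenyl]ethan-1-one
Conditions: BnBr, K2CO3, acetone, reflux
Reagents that add atoms: benzyl bromide 2, BrCc1ccccc1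
Why: Williamson etherification of the para-acyl phenol should be fast, and the weak base leaves the aryl fluoride intact.

**Step 9**
Reactants: 13 (3R,4S)-7-(benzyloxy)-4-[4-(benzyloxy)-5-bromo-2-methoxyphenyl]-3-[3-(benzyloxy)-2,4-dimethoxyphenyl]chromane; 15 1-[4-(benzyloxy)-2-fluorophenyl]ethan-1-one
Product: 16 1-[4-(benzyloxy)-2-fluorophenyl]-2-[2-(benzyloxy)-5-{(3R,4S)-7-(benzyloxy)-3-[3-(benzyloxy)-2,4-dimethoxyphenyl]chroman-4-yl}-4-methoxyphenyl]ethan-1-one
Conditions: 15 (1.5 equiv), Pd2(dba)3 (2 mol%), Xantphos (5 mol%), K3PO4, toluene, 90 °C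
Reagents that add atoms: none
Why: palladium-catalysed α-arylation of a methyl ketone should stop at mono-arylation with the ortho-benzyloxy aryl bromide, and the mild phosphate base spares the activated aryl fluoride.

**Step 10**
Reactants: 16 1-[4-(benzyloxy)-2-fluorophenyl]-2-[2-(benzyloxy)-5-{(3R,4S)-7-(benzyloxy)-3-[3-(benzyloxy)-2,4-dimethoxyphenyl]chroman-4-yl}-4-methoxyphenyl]ethan-1-one; 17 formaldehyde (charged as paraformaldehyde)
Product: 19 7-(benzyloxy)-3-[2-(benzyloxy)-5-{(3R,4S)-7-(benzyloxy)-3-[3-(benzyloxy)-2,4-dimethoxyphenyl]chroman-4-yl}-4-methoxyphenyl]chroman-4-one (both C3 epimers), via aldol adduct 18 (not isolated)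
Conditions: (CH2O)n (3 equiv), Cs2CO3 (2 equiv), DMSO, 25 → 70 °C
Reagents that add atoms: formaldehyde 17, C=O
Why: Proposed new method: carbonate deprotonates C3, the only acidic carbon (α to the C4 ketone and benzylic to ring B), the enolate adds to formaldehyde to form C2–C3, and the aldolate oxygen then attacks C8a of ring A, whose fluorine sits ortho to the C4 carbonyl, through a Meisenheimer adduct that expels fluoride and forms O1–C8a. The closest known reaction types are the stepwise aldol addition and base-mediated intramolecular SNAr cyclisation of β-hydroxy 2-fluorophenyl ketones to chroman-4-ones and the formaldehyde annulation of 2-hydroxydeoxybenzoins to isoflavanones; what is new is their fusion in one flask with formaldehyde as the two-atom C2–O1 unit. Ring C closes in a 6-exo-trig addition–elimination at the arene carbon, the six ring atoms being O1, C2, C3, C4, C4a and C8a. The new stereocentre C3 is not controlled here and forms as both epimers, because it stays enolisable next to C4=O and is fixed only in step 11 by catalyst-controlled dynamic kinetic resolution; the (3R,4S) centres of the lower unit carry no acidic hydrogen and are untouched. The step needs O-arylation to outrun E1cB loss of water from the aldol adduct and a second hydroxymethylation, which the substrate secures because aldol addition, dehydration and rehydration are all reversible while fluoride loss is not, and because only ring A carries a leaving group activated by an ortho carbonyl.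

**Step 11**
Reactants: 19 7-(benzyloxy)-3-[2-(benzyloxy)-5-{(3R,4S)-7-(benzyloxy)-3-[3-(benzyloxy)-2,4-dimethoxyphenyl]chroman-4-yl}-4-methoxyphenyl]chroman-4-one (both C3 epimers)
Product: 20 (3R,4R)-7-(benzyloxy)-3-[2-(benzyloxy)-5-{(3R,4S)-7-(benzyloxy)-3-[3-(benzyloxy)-2,4-dimethoxyphenyl]chroman-4-yl}-4-methoxyphenyl]chroman-4-ol (upper unit 3,4-cis)
Conditions: RuCl[(R,R)-TsDPEN](p-cymene) (3 mol%), HCO2H/Et3N (5:2), CH2Cl2/EtOAc, 40 °C
Reagents that add atoms: none
Why: Noyori–Ikariya transfer hydrogenation with dynamic kinetic resolution should funnel both interconverting C3 epimers into the (3R,4R)-cis carbinol under catalyst control, the lower-unit stereocentres being remote from the reacting carbonyl.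

**Step 12**
Reactants: 20 (3R,4R)-7-(benzyloxy)-3-[2-(benzyloxy)-5-{(3R,4S)-7-(benzyloxy)-3-[3-(benzyloxy)-2,4-dimethoxyphenyl]chroman-4-yl}-4-methoxyphenyl]chroman-4-ol
Product: 21 (3R)-3-{2-hydroxy-5-[(3R,4S)-7-hydroxy-3-(3-hydroxy-2,4-dimethoxyphenyl)chroman-4-yl]-4-methoxyphenyl}chroman-7-ol (target)
Conditions: H2 (3 atm), 10% Pd/C, AcOH (10 vol%), EtOAc/EtOH, 25 °C
Reagents that add atoms: none
Why: catalytic hydrogenolysis should cleave the four benzyl ethers and the benzylic C4–O bond of the upper unit (activated by the para oxygen at C7) in one operation, and C3 is not a reacting centre, so its (R) configuration should be retained.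

**Compound list**
1 | 2,6-dimethoxyphenol | COc1cccc(OC)c1O | starting material
2 | benzyl bromide | BrCc1ccccc1 | starting material
3 | 2-(benzyloxy)-1,3-dimethoxybenzene | COc1cccc(OC)c1OCc1ccccc1 | intermediate
4 | N-bromosuccinimide | O=C1CCC(=O)N1Br | starting material
5 | 3-(benzyloxy)-1-bromo-2,4-dimethoxybenzene | COc1ccc(Br)c(OC)c1OCc1ccccc1 | intermediate
6 | 7-hydroxychroman-4-one | O=C1CCOc2cc(O)ccc21 | starting material
7 | 7-(benzyloxy)chroman-4-one | O=C1CCOc2cc(OCc3ccccc3)ccc21 | intermediate
8 | rac-7-(benzyloxy)-3-[3-(benzyloxy)-2,4-dimethoxyphenyl]chroman-4-one | O=C1C(c2ccc(OC)c(OCc3ccccc3)c2OC)COc2cc(OCc3ccccc3)ccc21 | intermediate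
9 | (3R,4R)-7-(benzyloxy)-3-[3-(benzyloxy)-2,4-dimethoxyphenyl]chroman-4-ol | O[C@@H]1[C@H](c2ccc(OC)c(OCc3ccccc3)c2OC)COc2cc(OCc3ccccc3)ccc21 | intermediate
10 | 2-bromo-5-methoxyphenol | COc1ccc(Br)c(O)c1 | starting material
11 | (3R)-7-(benzyloxy)-3-[3-(benzyloxy)-2,4-dimethoxyphenyl]chroman-4-ylium cation | [CH+]1[C@H](c2ccc(OC)c(OCc3ccccc3)c2OC)COc2cc(OCc3ccccc3)ccc21 | intermediate
12 | 2-bromo-4-{(3R,4S)-7-(benzyloxy)-3-[3-(benzyloxy)-2,4-dimethoxyphenyl]chroman-4-yl}-5-methoxyphenol | COc1cc(O)c(Br)cc1[C@@H]1c2ccc(OCc3ccccc3)cc2OC[C@H]1c1ccc(OC)c(OCc2ccccc2)c1OC | intermediate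
13 | (3R,4S)-7-(benzyloxy)-4-[4-(benzyloxy)-5-bromo-2-methoxyphenyl]-3-[3-(benzyloxy)-2,4-dimethoxyphenyl]chromane | COc1cc(OCc2ccccc2)c(Br)cc1[C@@H]1c2ccc(OCc3ccccc3)cc2OC[C@H]1c1ccc(OC)c(OCc2ccccc2)c1OC | intermediate
14 | 1-(2-fluoro-4-hydroxyphenyl)ethan-1-one | CC(=O)c1ccc(O)cc1F | starting material
15 | 1-[4-(benzyloxy)-2-fluorophenyl]ethan-1-one | CC(=O)c1ccc(OCc2ccccc2)cc1F | intermediate
16 | 1-[4-(benzyloxy)-2-fluorophenyl]-2-[2-(benzyloxy)-5-{(3R,4S)-7-(benzyloxy)-3-[3-(benzyloxy)-2,4-dimethoxyphenyl]chroman-4-yl}-4-methoxyphenyl]ethan-1-one | COc1cc(OCc2ccccc2)c(CC(=O)c2ccc(OCc3ccccc3)cc2F)cc1[C@@H]1c2ccc(OCc3ccccc3)cc2OC[C@H]1c1ccc(OC)c(OCc2ccccc2)c1OC | intermediate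
17 | formaldehyde (charged as paraformaldehyde) | C=O | starting material
18 | aldol adduct: 1-[4-(benzyloxy)-2-fluorophenyl]-3-hydroxy-2-[2-(benzyloxy)-5-{(3R,4S)-7-(benzyloxy)-3-[3-(benzyloxy)-2,4-dimethoxyphenyl]chroman-4-yl}-4-methoxyphenyl]propan-1-one (both epimers at the new CH; present as its alkoxide) | COc1cc(OCc2ccccc2)c(C(CO)C(=O)c2ccc(OCc3ccccc3)cc2F)cc1[C@@H]1c2ccc(OCc3ccccc3)cc2OC[C@H]1c1ccc(OC)c(OCc2ccccc2)c1OC | intermediate
19 | 7-(benzyloxy)-3-[2-(benzyloxy)-5-{(3R,4S)-7-(benzyloxy)-3-[3-(benzyloxy)-2,4-dimethoxyphenyl]chroman-4-yl}-4-methoxyphenyl]chroman-4-one (both C3 epimers) | COc1cc(OCc2ccccc2)c(C2COc3cc(OCc4ccccc4)ccc3C2=O)cc1[C@@H]1c2ccc(OCc3ccccc3)cc2OC[C@H]1c1ccc(OC)c(OCc2ccccc2)c1OC | intermediate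
20 | (3R,4R)-7-(benzyloxy)-3-[2-(benzyloxy)-5-{(3R,4S)-7-(benzyloxy)-3-[3-(benzyloxy)-2,4-dimethoxyphenyl]chroman-4-yl}-4-methoxyphenyl]chroman-4-ol | COc1cc(OCc2ccccc2)c([C@@H]2COc3cc(OCc4ccccc4)ccc3[C@@H]2O)cc1[C@@H]1c2ccc(OCc3ccccc3)cc2OC[C@H]1c1ccc(OC)c(OCc2ccccc2)c1OC | intermediate
21 | (3R)-3-{2-hydroxy-5-[(3R,4S)-7-hydroxy-3-(3-hydroxy-2,4-dimethoxyphenyl)chroman-4-yl]-4-methoxyphenyl}chroman-7-ol | COc1cc(O)c([C@@H]2COc3cc(O)ccc3C2)cc1[C@@H]1c2ccc(O)cc2OC[C@H]1c1ccc(OC)c(O)c1OC | target

Total steps: 12. Longest linear sequence: 10 steps (steps 1, 2, 4, 5, 6, 7, 9, 10, 11, 12).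

**Steps most likely to fail**

Step 10 (Proposed new method). The aldol adduct may lose water by E1cB faster than its alkoxide displaces fluoride, and the resulting enone may be consumed by Michael addition of a second enolate. Hydroxymethylation may also occur twice at C3. Fallback: the pyran ring would be brought in preformed instead of being closed. The fallback sets out from aryl bromide 13, which would be coupled with 7-(benzyloxy)chroman-4-one 7 by the known palladium-catalysed chromanone α-arylation of step 4 (Pd2(dba)3, XPhos, NaOtBu, toluene, 80 °C). This should give isoflavanone 19 directly, where the route is rejoined; steps 8 and 9 are then not needed and no compound outside the list is made (F0).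

Step 6. The cation may lose the C3 proton reversibly, which would erode the C3 configuration; the carbinol may alkylate its own electron-rich rings; attack may occur at the phenol oxygen; and facial selectivity at C4 may be incomplete. Fallback: the catalytic dehydrative coupling of two free hydroxy partners would be replaced by a pre-activated donor and a capped acceptor, ionised at low temperature. Setting out from 9, acetylation (Ac2O, pyridine, DMAP) would give (3R,4R)-7-(benzyloxy)-3-[3-(benzyloxy)-2,4-dimethoxyphenyl]chroman-4-yl acetate F1, and phenol 10 would be benzylated (BnBr, K2CO3) to 2-(benzyloxy)-1-bromo-4-methoxybenzene F2. F1 would then be ionised with catalytic TMSOTf in CH2Cl2 at −78 °C in the presence of excess F2, which has no free hydroxyl and only one accessible activated carbon. This should give 13 directly, where the route is rejoined (step 7 is then not needed).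

Step 12. Acid-promoted loss of water across C3–C4 followed by unselective return of hydrogen would erode the upper C3 configuration, and the benzylic C4–O bond may be cleaved incompletely. Fallback: the C4 oxygen would be removed by a radical path that passes through neither a cation nor an alkene, separate from debenzylation. Setting out from 20, 1,1'-thiocarbonyldiimidazole (THF, 60 °C) would give O-{(3R,4R)-7-(benzyloxy)-3-[2-(benzyloxy)-5-{(3R,4S)-7-(benzyloxy)-3-[3-(benzyloxy)-2,4-dimethoxyphenyl]chroman-4-yl}-4-methoxyphenyl]chroman-4-yl} 1H-imidazole-1-carbothioate F3. Barton–McCombie reduction (Bu3SnH, AIBN, toluene, 90 °C) would give (3R)-7-(benzyloxy)-3-[2-(benzyloxy)-5-{(3R,4S)-7-(benzyloxy)-3-[3-(benzyloxy)-2,4-dimethoxyphenyl]chroman-4-yl}-4-methoxyphenyl]chromane F4. Neutral hydrogenolysis (H2, 10% Pd/C, EtOAc/EtOH) would then release the four phenols and return to 21.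

**Further compounds**
F0 | step 10 | none | none
F1 | step 6 | (3R,4R)-7-(benzyloxy)-3-[3-(benzyloxy)-2,4-dimethoxyphenyl]chroman-4-yl acetate | CC(=O)O[C@@H]1[C@H](c2ccc(OC)c(OCc3ccccc3)c2OC)COc2cc(OCc3ccccc3)ccc21
F2 | step 6 | 2-(benzyloxy)-1-bromo-4-methoxybenzene | COc1ccc(Br)c(OCc2ccccc2)c1
F3 | step 12 | O-{(3R,4R)-7-(benzyloxy)-3-[2-(benzyloxy)-5-{(3R,4S)-7-(benzyloxy)-3-[3-(benzyloxy)-2,4-dimethoxyphenyl]chroman-4-yl}-4-methoxyphenyl]chroman-4-yl} 1H-imidazole-1-carbothioate | COc1cc(OCc2ccccc2)c([C@@H]2COc3cc(OCc4ccccc4)ccc3[C@@H]2OC(=S)n2ccnc2)cc1[C@@H]1c2ccc(OCc3ccccc3)cc2OC[C@H]1c1ccc(OC)c(OCc2ccccc2)c1OC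
F4 | step 12 | (3R)-7-(benzyloxy)-3-[2-(benzyloxy)-5-{(3R,4S)-7-(benzyloxy)-3-[3-(benzyloxy)-2,4-dimethoxyphenyl]chroman-4-yl}-4-methoxyphenyl]chromane | COc1cc(OCc2ccccc2)c([C@@H]2COc3cc(OCc4ccccc4)ccc3C2)cc1[C@@H]1c2ccc(OCc3ccccc3)cc2OC[C@H]1c1ccc(OC)c(OCc2ccccc2)c1OC
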